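**Plan**

- Locants follow eudesmane numbering: ring A is C1–C5 plus C10 (ester oxygen on C3, C4=C5, methyl C15 on C4); ring B is C5–C10 (C11 on C7, acetate on C8, methyl C14 on C10); C12 is the ester carbonyl and C13 the methylene.
- Enabling feature: on ring B, O8 is axial on the β face, 1,3-syn to C14, and C11 is cis to it on the equatorial bond of C7. O8–C12–C11 is thus a three-atom bridge from C8 to a C7–H bond, i.e. a cis-fused 12,8-lactone that a tethered carbene can close.
- Retrosynthesis: cut the acyl–O bonds at O3 and O8 and the C12–OMe bond (back to the α-methylene 12,8β-lactone), remove C13, cut C7–C11 (diazoacetate on O8), cut O8–C12, then cut C4–C5 and C1–C10 of ring A.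
- Forward order: ring B is bought as ketone 1; ring A is annulated (steps 1–3); the lactone ring closes in step 10; the lactone is then methylenated and opened, and the three esters go on last.
- Stereochemistry: C10 from the Michael addition of the (R)-1-phenylethylamine imine; C3 from substrate-controlled Luche reduction; C8 from equatorial hydride delivery opposite the axial C14; C7 from retentive insertion into the equatorial C7–H, relayed by C8.

Key step: step 10

Assumption: of the two enantiomeric Rh2(MEPY)4 catalysts, one is taken to be matched to the C7 methylene; the substrate bias points the same way, and a calibration run settles the choice of catalyst.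

**Route**

Step 1
Reactants: 1 racemic 7-methyl-1,4-dioxaspiro[4.5]decan-8-one; 2 (R)-1-phenylethylamine
Product: 3 N-[(R)-1-phenylethyl]imine of ketone 1 (epimeric at the methyl-bearing carbon)
Conditions: toluene, reflux, azeotropic removal of water
Reagents that add atoms: none
Why: Imine condensation driven by water removal; the α-centre of racemic 1 does not matter because it becomes sp2 in the secondary enamine tautomer that reacts in step 2.

Step 2
Reactants: 3 imine; 4 ethyl vinyl ketone (pent-1-en-3-one)
Product: 6 (7R)-7-methyl-7-(3-oxopentyl)-1,4-dioxaspiro[4.5]decan-8-one, via Michael adduct imine 5 (not isolated)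
Conditions: 4 (1.3 equiv), hydroquinone (trace), THF, 20 → 40 °C; then 20% aq AcOH, 20 °C
Reagents that add atoms: water, O
Why: Asymmetric Michael addition of a chiral imine through its more substituted secondary enamine tautomer (compact aza-ene-like transition state with N–H transfer) alkylates the enamine face anti to the phenyl group, which for the (R)-amine should create quaternary C10 in the R configuration while both enantiomers of 1 converge; dilute acid then hydrolyses the imine and leaves the dioxolane intact.

Step 3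
Reactants: 6 diketone
Product: 8 (10R)-11,12,13-trinoreudesm-4-ene-3,8-dione 8-ethylene ketal [(4aR)-6,6-ethylenedioxy-1,4a-dimethyl-4,4a,5,6,7,8-hexahydronaphthalen-2(3H)-one], via aldol ketol 7 (not isolated)
Conditions: NaOMe, MeOH, 60 °C
Reagents that add atoms: none
Why: Intramolecular aldol condensation (second half of a Robinson annulation): the ethyl-ketone methylene closes onto the ring carbonyl in a six-membered ring and the ketol dehydrates to the tetrasubstituted C4=C5 enone; quaternary C10 cannot epimerise.

Step 4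
Reactants: 8 enone ketal
Product: 9 (3S,10R)-8,8-ethylenedioxy-11,12,13-trinoreudesm-4-en-3β-ol
Conditions: NaBH4, CeCl3·7H2O, MeOH, −40 → 0 °C
Reagents that add atoms: none
Why: Luche 1,2-reduction; hydride should add axially to the half-chair enone on the α face, as in 4-en-3-one steroids, giving the pseudo-equatorial 3β-alcohol (3S) cis to C14, the minor epimer being removed by chromatography.

Step 5
Reactants: 9 allylic alcohol
Product: 10 (3S,10R)-3β-(tert-butyldimethylsilyloxy)-8,8-ethylenedioxy-11,12,13-trinoreudesm-4-ene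
Conditions: TBSCl, imidazole, DMAP (cat.), DMF, 20 °C
Reagents that add atoms: tert-butyldimethylsilyl chloride, CC(C)(C)[Si](C)(C)Cl
Why: Standard silylation of a secondary alcohol; the ether masks O3 through the enolate, saponification and acylation steps that follow.

Step 6
Reactants: 10 silyl ether ketal
Product: 11 (3S,10R)-3β-(tert-butyldimethylsilyloxy)-11,12,13-trinoreudesm-4-en-8-one
Conditions: PPTS (cat.), acetone/H2O 9:1, 55 °C
Reagents that add atoms: water, O
Why: Mild acid-catalysed ketal hydrolysis under conditions that secondary TBS ethers normally tolerate; the ketone is γ,δ to the alkene and flanked by quaternary C10, so no conjugation or epimerisation path is open.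

Step 7
Reactants: 11 ketone
Product: 12 (3S,8S,10R)-3β-(tert-butyldimethylsilyloxy)-11,12,13-trinoreudesm-4-en-8β-ol (hydroxyl axial, cis to C14)
Conditions: LiBH(s-Bu)3, THF, −78 °C; then NaOH, H2O2, 0 °C
Reagents that add atoms: none
Why: Bulky-hydride reduction of a cyclohexanone; the axial β trajectory is blocked by the syn-axial C14 methyl, so hydride should arrive equatorially on the α face and give the axial 8β-alcohol (8S).

Step 8
Reactants: 12 alcohol; 13 bromoacetyl bromide
Product: 14 8β-bromoacetate of 12
Conditions: pyridine, CH2Cl2, −10 → 0 °C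
Reagents that add atoms: none
Why: Acylation of the hindered axial alcohol by a highly reactive acyl bromide with pyridine as acid scavenger; short reaction time at low temperature limits N-alkylation of pyridine.

Step 9
Reactants: 14 bromoacetate
Product: 16 8β-diazoacetate (3S,8S,10R), via N-alkylated ditosylhydrazide 15 (not isolated)
Conditions: TsNHNHTs, DBU, THF, 0 °C
Reagents that add atoms: N,N'-ditosylhydrazine, Cc1ccc(cc1)S(=O)(=O)NNS(=O)(=O)c1ccc(C)cc1
Why: The hydrazide anion displaces bromide and two base-induced sulfinate eliminations (Bamford–Stevens-type) release the diazoacetate under conditions that leave the silyl ether and the ester untouched.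

Step 10
Reactants: 16 diazoacetate
Product: 17 (3S,7R,8R,10R)-3β-(tert-butyldimethylsilyloxy)-13-noreudesm-4-en-12,8β-olide (cis-fused γ-lactone; H7 and H8 both α)
Conditions: Rh2(MEPY)4 [dirhodium tetrakis(methyl 2-oxopyrrolidine-5-carboxylate)] (1 mol %, the matched enantiomer), CH2Cl2, 40 °C, 16 added over 10 h by syringe pump
Reagents that add atoms: none
Why: Loss of N2 from 16 at the rhodium carboxamidate gives an electrophilic rhodium carbene at C11 that inserts into a C–H bond through a concerted three-centre transition state with retention at carbon, the reaction type established for secondary cycloalkyl and steroidal diazoacetates with this catalyst family. The lactone closes as a five-membered ring by 1,5-insertion, and because the ester oxygen is axial on C8 the tether reaches only the cis, equatorial hydrogens on C7 and C9, so the ring fusion must be cis. The new stereocentre C7 is controlled by C8: retentive insertion into the 7β equatorial C–H places C11 β and equatorial, which is 7R (C8 changes from S to R only because the CIP ranking of C7 and C9 changes). The selectivity required is C7–H over C9–H; the substrate should supply it because C9 is neopentylic, next to quaternary C10 whose axial methyl lies syn to the ester, and the ligand enantiomer is chosen to pair with the C7 methylene. Six-membered closure onto the allylic axial C6–H, β-lactone formation at C8–H, attack on the hindered tetrasubstituted C4=C5 bond and carbene dimerisation should be held back by the five-ring preference of carboxamidate carbenes and by slow addition.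

Step 11
Reactants: 17 lactone
Product: 19 (11S)-11-(dimethylaminomethyl) derivative of lactone 17, via lithium enolate 18 (not isolated)
Conditions: LiN(i-Pr)2, THF, −78 °C; then Me2N=CH2 iodide, −78 → 20 °C
Reagents that add atoms: N,N-dimethylmethyleneiminium iodide, C=[N+](C)C.[I-]
Why: Mannich aminomethylation of the lactone enolate; the iminium ion should approach the convex face of the cis-fused bicycle, cis to H7, giving mainly the 11S epimer, a centre that is erased in step 12.

Step 12
Reactants: 19 Mannich base
Product: 21 (3S,7R,8R,10R)-3β-(tert-butyldimethylsilyloxy)eudesma-4,11(13)-dien-12,8β-olide, via trimethylammonium iodide 20 (not isolated)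
Conditions: MeI, MeOH, 20 °C; evaporate; NaHCO3 (aq), CH2Cl2, 20 °C
Reagents that add atoms: none
Why: Quaternisation followed by E1cB (Hofmann-type) loss of trimethylamine through the lactone enolate gives the exocyclic methylene, the standard two-stage α-methylenation of cis-fused γ-lactones.

Step 13
Reactants: 21 α-methylene lactone
Product: 23 methyl (3S,7R,8R,10R)-3β-(tert-butyldimethylsilyloxy)-8β-hydroxyeudesma-4,11(13)-dien-12-oate, via potassium carboxylate 22 (not isolated)
Conditions: KOH (1.05 equiv), THF/H2O, 20 °C; evaporate to dryness; MeI, DMF, 0 → 20 °C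
Reagents that add atoms: potassium hydroxide, [K+].[OH-]; iodomethane, CI
Why: Saponification by acyl–oxygen cleavage keeps the C8 configuration, and O-alkylation of the dry carboxylate salt forms the methyl ester without passing through the free hydroxy acid, which would re-close; hydroxy acids of this cis 12,8β type are known to be isolable, and 23 is carried straight into step 14.

Step 14
Reactants: 23 hydroxy ester
Product: 24 methyl (3S,7R,8R,10R)-8β-acetoxy-3β-(tert-butyldimethylsilyloxy)eudesma-4,11(13)-dien-12-oate
Conditions: Ac2O, DMAP, pyridine, 0 → 20 °C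
Reagents that add atoms: acetic anhydride, CC(=O)OC(C)=O
Why: DMAP-catalysed acetylation caps the hindered axial 8β-hydroxyl with an excess of a fast acyl donor so that intermolecular acylation outruns relactonisation.

Step 15
Reactants: 24 silyl ether
Product: 25 methyl (3S,7R,8R,10R)-8β-acetoxy-3β-hydroxyeudesma-4,11(13)-dien-12-oate
Conditions: HF·pyridine, pyridine, THF, 0 → 20 °C
Reagents that add atoms: none
Why: Buffered fluoride cleavage of the Si–O bond leaves the C3–O bond, the acetate and the acrylate untouched and avoids the basic alkoxide that unbuffered fluoride would generate.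

Step 16
Reactants: 25 allylic alcohol; 26 (E)-3-methylpent-2-enoic acid
Product: 28 methyl (3S,7R,8R,10R)-8β-acetoxy-3β-[(E)-3-methylpent-2-enoyloxy]eudesma-4,11(13)-dien-12-oate (CNP0118541.1), via O-acylisourea 27 (not isolated)
Conditions: DCC, DMAP (0.2 equiv), CH2Cl2, 0 → 20 °C
Reagents that add atoms: none
Why: Steglich esterification acylates the equatorial allylic alcohol with retention at C3; no amine base beyond catalytic DMAP and low temperature are chosen to suppress γ-deprotonation of the activated acid and so keep the E geometry.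

**Compound list**

1 | racemic 7-methyl-1,4-dioxaspiro[4.5]decan-8-one | CC1CC2(CCC1=O)OCCO2 | starting material
2 | (R)-1-phenylethylamine | C[C@@H](N)c1ccccc1 | starting material
3 | N-[(R)-1-phenylethyl]imine of 1 | CC1CC2(CCC1=N[C@H](C)c1ccccc1)OCCO2 | intermediate
4 | ethyl vinyl ketone (pent-1-en-3-one) | C=CC(=O)CC | starting material
5 | N-[(R)-1-phenylethyl]imine of diketone 6 at the ring carbonyl (formed in situ) | CCC(=O)CC[C@]1(C)CC2(CCC1=N[C@H](C)c1ccccc1)OCCO2 | intermediate
6 | (7R)-7-methyl-7-(3-oxopentyl)-1,4-dioxaspiro[4.5]decan-8-one | CCC(=O)CC[C@]1(C)CC2(CCC1=O)OCCO2 | intermediate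
7 | aldol ketol, 5-hydroxy-3-oxo decalin 8-ketal (C4 and C5 epimers, formed in situ) | CC1C(=O)CC[C@]2(C)CC3(CCC12O)OCCO3 | intermediate
8 | (10R)-11,12,13-trinoreudesm-4-ene-3,8-dione 8-ethylene ketal | O=C1CC[C@]2(C)CC3(CCC2=C1C)OCCO3 | intermediate
9 | (3S,10R)-8,8-ethylenedioxy-11,12,13-trinoreudesm-4-en-3β-ol | O[C@H]1CC[C@]2(C)CC3(CCC2=C1C)OCCO3 | intermediate
10 | (3S,10R)-3β-(tert-butyldimethylsilyloxy)-8,8-ethylenedioxy-11,12,13-trinoreudesm-4-ene | CC(C)(C)[Si](C)(C)O[C@H]1CC[C@]2(C)CC3(CCC2=C1C)OCCO3 | intermediate
11 | (3S,10R)-3β-(tert-butyldimethylsilyloxy)-11,12,13-trinoreudesm-4-en-8-one | CC(C)(C)[Si](C)(C)O[C@H]1CC[C@]2(C)CC(=O)CCC2=C1C | intermediate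
12 | (3S,8S,10R)-3β-(tert-butyldimethylsilyloxy)-11,12,13-trinoreudesm-4-en-8β-ol | CC(C)(C)[Si](C)(C)O[C@H]1CC[C@]2(C)C[C@@H](O)CCC2=C1C | intermediate
13 | bromoacetyl bromide | BrCC(=O)Br | starting material
14 | 8β-bromoacetate of 12 | CC(C)(C)[Si](C)(C)O[C@H]1CC[C@]2(C)C[C@@H](OC(=O)CBr)CCC2=C1C | intermediate
15 | 8β-[2-(1,2-ditosylhydrazin-1-yl)acetate] of 12 (formed in situ) | CC(C)(C)[Si](C)(C)O[C@H]1CC[C@]2(C)C[C@@H](OC(=O)CN(NS(=O)(=O)c3ccc(C)cc3)S(=O)(=O)c3ccc(C)cc3)CCC2=C1C | intermediate
16 | 8β-diazoacetate of 12 (3S,8S,10R) | CC(C)(C)[Si](C)(C)O[C@H]1CC[C@]2(C)C[C@@H](OC(=O)C=[N+]=[N-])CCC2=C1C | intermediate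
17 | (3S,7R,8R,10R)-3β-(tert-butyldimethylsilyloxy)-13-noreudesm-4-en-12,8β-olide | O=C1C[C@H]2CC3=C(C)[C@@H](O[Si](C)(C)C(C)(C)C)CC[C@]3(C)C[C@H]2O1 | intermediate
18 | lithium enolate of lactone 17 (formed in situ) | [Li+].[O-]C1=C[C@H]2CC3=C(C)[C@@H](O[Si](C)(C)C(C)(C)C)CC[C@]3(C)C[C@H]2O1 | intermediate
19 | (11S)-11-(dimethylaminomethyl) lactone | O=C1[C@H](CN(C)C)[C@H]2CC3=C(C)[C@@H](O[Si](C)(C)C(C)(C)C)CC[C@]3(C)C[C@H]2O1 | intermediate
20 | trimethylammonium iodide of 19 (formed in situ) | O=C1[C@H](C[N+](C)(C)C)[C@H]2CC3=C(C)[C@@H](O[Si](C)(C)C(C)(C)C)CC[C@]3(C)C[C@H]2O1.[I-] | intermediate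
21 | (3S,7R,8R,10R)-3β-(tert-butyldimethylsilyloxy)eudesma-4,11(13)-dien-12,8β-olide | O=C1C(=C)[C@H]2CC3=C(C)[C@@H](O[Si](C)(C)C(C)(C)C)CC[C@]3(C)C[C@H]2O1 | intermediate
22 | potassium 3β-(tert-butyldimethylsilyloxy)-8β-hydroxyeudesma-4,11(13)-dien-12-oate (formed in situ) | C=C(C(=O)[O-])[C@H]1CC2=C(C)[C@@H](O[Si](C)(C)C(C)(C)C)CC[C@]2(C)C[C@H]1O.[K+] | intermediate
23 | methyl (3S,7R,8R,10R)-3β-(tert-butyldimethylsilyloxy)-8β-hydroxyeudesma-4,11(13)-dien-12-oate | C=C(C(=O)OC)[C@H]1CC2=C(C)[C@@H](O[Si](C)(C)C(C)(C)C)CC[C@]2(C)C[C@H]1O | intermediate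
24 | methyl (3S,7R,8R,10R)-8β-acetoxy-3β-(tert-butyldimethylsilyloxy)eudesma-4,11(13)-dien-12-oate | C=C(C(=O)OC)[C@H]1CC2=C(C)[C@@H](O[Si](C)(C)C(C)(C)C)CC[C@]2(C)C[C@H]1OC(C)=O | intermediate
25 | methyl (3S,7R,8R,10R)-8β-acetoxy-3β-hydroxyeudesma-4,11(13)-dien-12-oate | C=C(C(=O)OC)[C@H]1CC2=C(C)[C@@H](O)CC[C@]2(C)C[C@H]1OC(C)=O | intermediate
26 | (E)-3-methylpent-2-enoic acid | CC/C(C)=C/C(=O)O | starting material
27 | O-acylisourea from 26 and DCC (formed in situ) | CC/C(C)=C/C(=O)OC(=NC1CCCCC1)NC1CCCCC1 | intermediate
28 | methyl (3S,7R,8R,10R)-8β-acetoxy-3β-[(E)-3-methylpent-2-enoyloxy]eudesma-4,11(13)-dien-12-oate (CNP0118541.1) | C=C(C(=O)OC)[C@H]1CC2=C(C)[C@@H](OC(=O)/C=C(\C)CC)CC[C@]2(C)C[C@H]1OC(C)=O | target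

**Totals**

Total step count: 16. Longest linear sequence: 16 steps (1 → 28); compounds 2, 4, 13 and 26 enter as single reagents.

**Steps most likely to fail**

Step 10. The carbene may leak to C9–H or to the allylic axial C6–H (six-membered lactone), or be lost to dimerisation, so that the wanted lactone is formed only in part. The fallback makes the C7–C11 bond by enolate alkylation instead. It sets out from ketone 11: LiN(i-Pr)2 in THF at −78 °C should deprotonate C7, since C9 is screened by quaternary C10. Alkylation with methyl bromoacetate and equilibration with NaOMe in MeOH to the equatorial epimer should give methyl (3S,7R,10R)-3β-(tert-butyldimethylsilyloxy)-8-oxo-13-noreudesm-4-en-12-oate F1. LiBH(s-Bu)3 then delivers hydride equatorially as in step 7 to give the 8β-hydroxy ester F2, whose axial oxygen closes onto the ester, and the sequence comes back to the route at lactone 17.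

Step 13. The free 8β-hydroxyl may re-close onto C12 during neutralisation, methylation or the slow acetylation of this hindered alcohol, and hydroxide may add to the acrylate. The fallback lowers C12 to the alcohol level so that no acyl carbon is within reach while O8 is capped. It sets out from methylene lactone 21: i-Bu2AlH (CH2Cl2, −78 → 0 °C) should give the 8β,12-diol F3; TESCl and imidazole at −20 °C silylate the primary allylic hydroxyl to give the 12-O-triethylsilyl ether F4; Ac2O, DMAP and pyridine give the 8β-acetate F5; PPTS in MeOH at 0 °C removes only the primary silyl group to give the 12-ol F6; MnO2 gives the enal F7; Pinnick oxidation (NaClO2, NaH2PO4, 2-methylbut-2-ene) gives the acrylic acid F8; Me3SiCHN2 in toluene/MeOH methylates it, and the sequence comes back to the route at acetate 24.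

Step 2. Ethyl vinyl ketone is a sluggish, polymerisation-prone acceptor, and slow conversion would let an unselective background alkylation erode the enantiomeric purity on which the whole series rests. The fallback uses the more reactive methyl acrylate and brings in the ethyl ketone carbons afterwards (Fujimoto–Belleau sequence). It sets out from imine 3: methyl acrylate should give the acrylate adduct imine F9, which aqueous AcOH hydrolyses to the keto ester F10 with the same sense of induction; LiOH gives the keto acid F11; Ac2O and NaOAc at 120 °C close the enol δ-lactone F12; EtMgBr (1 equiv, THF, −78 °C) opens it to the ethyl ketone, and aqueous work-up comes back to the route at diketone 6.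

**Further compounds**

F1 | step 10 | methyl (3S,7R,10R)-3β-(tert-butyldimethylsilyloxy)-8-oxo-13-noreudesm-4-en-12-oate | COC(=O)C[C@H]1CC2=C(C)[C@@H](O[Si](C)(C)C(C)(C)C)CC[C@]2(C)CC1=O
F2 | step 10 | methyl (3S,7R,8R,10R)-3β-(tert-butyldimethylsilyloxy)-8β-hydroxy-13-noreudesm-4-en-12-oate | COC(=O)C[C@H]1CC2=C(C)[C@@H](O[Si](C)(C)C(C)(C)C)CC[C@]2(C)C[C@H]1O
F3 | step 13 | (3S,7R,8R,10R)-3β-(tert-butyldimethylsilyloxy)eudesma-4,11(13)-diene-8β,12-diol | C=C(CO)[C@H]1CC2=C(C)[C@@H](O[Si](C)(C)C(C)(C)C)CC[C@]2(C)C[C@H]1O
F4 | step 13 | 12-O-triethylsilyl ether of F3 | C=C(CO[Si](CC)(CC)CC)[C@H]1CC2=C(C)[C@@H](O[Si](C)(C)C(C)(C)C)CC[C@]2(C)C[C@H]1O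
F5 | step 13 | 8β-acetate of F4 | C=C(CO[Si](CC)(CC)CC)[C@H]1CC2=C(C)[C@@H](O[Si](C)(C)C(C)(C)C)CC[C@]2(C)C[C@H]1OC(C)=O
F6 | step 13 | (3S,7R,8R,10R)-8β-acetoxy-3β-(tert-butyldimethylsilyloxy)eudesma-4,11(13)-dien-12-ol | C=C(CO)[C@H]1CC2=C(C)[C@@H](O[Si](C)(C)C(C)(C)C)CC[C@]2(C)C[C@H]1OC(C)=O
F7 | step 13 | (3S,7R,8R,10R)-8β-acetoxy-3β-(tert-butyldimethylsilyloxy)eudesma-4,11(13)-dien-12-al | C=C(C=O)[C@H]1CC2=C(C)[C@@H](O[Si](C)(C)C(C)(C)C)CC[C@]2(C)C[C@H]1OC(C)=O
F8 | step 13 | (3S,7R,8R,10R)-8β-acetoxy-3β-(tert-butyldimethylsilyloxy)eudesma-4,11(13)-dien-12-oic acid | C=C(C(=O)O)[C@H]1CC2=C(C)[C@@H](O[Si](C)(C)C(C)(C)C)CC[C@]2(C)C[C@H]1OC(C)=O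
F9 | step 2 | N-[(R)-1-phenylethyl]imine of keto ester F10 | COC(=O)CC[C@]1(C)CC2(CCC1=N[C@H](C)c1ccccc1)OCCO2
F10 | step 2 | methyl 3-[(7R)-7-methyl-8-oxo-1,4-dioxaspiro[4.5]decan-7-yl]propanoate | COC(=O)CC[C@]1(C)CC2(CCC1=O)OCCO2
F11 | step 2 | 3-[(7R)-7-methyl-8-oxo-1,4-dioxaspiro[4.5]decan-7-yl]propanoic acid | OC(=O)CC[C@]1(C)CC2(CCC1=O)OCCO2
F12 | step 2 | enol δ-lactone of keto acid F11 (C5=C6 enol, ketal intact, R at the quaternary carbon) | O=C1CC[C@]2(C)CC3(CC=C2O1)OCCO3
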